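**Retrosynthetic overview**
- The target comes from O-methylation of the 2,5-dihydroxyquinone, which comes from hydrolysis of both C–Cl bonds of a 2,5-dichloro-3,6-bis(indolyl)-1,4-benzoquinone.
- Key disconnection: the quinone C6–indole C3 bond, formed by intermolecular acid-promoted Michael addition of 7-prenylindole to 2,5-dichloro-3-(indol-3-yl)-1,4-benzoquinone, then re-oxidation.
- That mono-indolyl quinone comes from the same Michael addition/oxidation of indole with 2,5-dichloro-1,4-benzoquinone.
- 7-Prenylindole comes from indoline by N-(1,1-dimethylpropargyl)ation, semihydrogenation, aza-Claisen shift to C7 and dehydrogenation.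
- Ring order: no ring is built; the quinone ring and both indole bicycles are bought intact, and the pyrrole ring of the prenylated unit is carried as indoline and aromatised at the end of its branch.

Assumption: the target has no stereocentre and no stereogenic double bond, so it is achiral and no stereocontrol is needed; 2,5-dichloro-1,4-benzoquinone and 3-chloro-3-methylbut-1-yne are taken as purchasable.

**Route**

Step 1
Reactants: 1 indoline; 2 3-chloro-3-methylbut-1-yne
Product: 3 1-(2-methylbut-3-yn-2-yl)indoline
Conditions: CuCl (5 mol %), Et3N (1.5 equiv), THF, 0 °C to rt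
Reagents that add atoms: none
Why: Copper-catalysed propargylic amination (Hennion-type substitution) of the tertiary propargylic chloride lets the secondary amine capture the copper-stabilised propargyl cation at the tertiary carbon.

Step 2
Reactants: 3 1-(2-methylbut-3-yn-2-yl)indoline
Product: 4 1-(2-methylbut-3-en-2-yl)indoline
Conditions: H2 (1 atm), Pd/CaCO3 poisoned with Pb(OAc)2, quinoline, EtOAc, rt, stopped after 1 equiv H2
Reagents that add atoms: none
Why: Lindlar semihydrogenation reduces the terminal alkyne to the alkene and stops there because the poisoned palladium surface binds alkenes poorly.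

Step 3
Reactants: 4 1-(2-methylbut-3-en-2-yl)indoline
Product: 5 7-(3-methylbut-2-en-1-yl)indoline
Conditions: TsOH·H2O (0.2 equiv), MeCN/H2O 10:1, 80 °C
Reagents that add atoms: none
Why: N-protonation accelerates an aromatic aza-Claisen (3-aza-Cope) [3,3] shift to the only free ortho carbon (C7), which inverts the 1,1-dimethylallyl group into a linear prenyl group before rearomatisation.

Step 4
Reactants: 5 7-(3-methylbut-2-en-1-yl)indoline
Product: 6 7-(3-methylbut-2-en-1-yl)-1H-indole
Conditions: activated MnO2 (10 equiv), CH2Cl2, rt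
Reagents that add atoms: none
Why: MnO2 dehydrogenation of the indoline is driven by aromatisation to the indole and leaves the isolated trisubstituted alkene untouched.

Step 5
Reactants: 7 1H-indole; 8 2,5-dichloro-1,4-benzoquinone
Product: 10 2,5-dichloro-3-(1H-indol-3-yl)-1,4-benzoquinone, via indolyl-dichlorohydroquinone 9 (not isolated)
Conditions: 8 (1.2 equiv), AcOH, rt, 16 h; concentrate; then DDQ (1.2 equiv), THF, rt
Reagents that add atoms: none
Why: Acid-promoted Michael addition of the enamine-like indole C3 to an unsubstituted β-carbon of the quinone gives the hydroquinone after tautomerisation, and the stronger oxidant DDQ returns it to the quinone.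

Step 6
Reactants: 10 2,5-dichloro-3-(1H-indol-3-yl)-1,4-benzoquinone; 6 7-(3-methylbut-2-en-1-yl)-1H-indole
Product: 12 2,5-dichloro-3-(1H-indol-3-yl)-6-[7-(3-methylbut-2-en-1-yl)-1H-indol-3-yl]-1,4-benzoquinone, via bis(indolyl)-dichlorohydroquinone 11 (not isolated)
Conditions: 6 (1.2 equiv), AcOH, rt to 40 °C, 24–48 h; concentrate; then DDQ (1.0 equiv), THF, 0 °C to rt
Reagents that add atoms: none
Why: The key intermolecular Michael addition can only occur at the single remaining C–H carbon (C6) of the quinone, AcOH is mild enough to spare the prenyl group, and DDQ oxidation of the hydroquinone is much faster than any attack on the allylic positions.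

Step 7
Reactants: 12 2,5-dichloro-3-(1H-indol-3-yl)-6-[7-(3-methylbut-2-en-1-yl)-1H-indol-3-yl]-1,4-benzoquinone
Product: 13 2,5-dihydroxy-3-(1H-indol-3-yl)-6-[7-(3-methylbut-2-en-1-yl)-1H-indol-3-yl]-1,4-benzoquinone
Conditions: 10% aq NaOH/MeOH 1:4, reflux, 2 h; then 1 M HCl to pH 2
Reagents that add atoms: sodium hydroxide, [Na+].[OH-]
Why: Each chloride sits on a vinylogous acyl chloride and is replaced by addition–elimination (vinylic nucleophilic substitution), driven by formation of the stabilised dianion of the vinylogous acid.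

Step 8
Reactants: 13 2,5-dihydroxy-3-(1H-indol-3-yl)-6-[7-(3-methylbut-2-en-1-yl)-1H-indol-3-yl]-1,4-benzoquinone
Product: 14 2,5-dimethoxy-3-(1H-indol-3-yl)-6-[7-(3-methylbut-2-en-1-yl)-1H-indol-3-yl]-1,4-benzoquinone
Conditions: Me2SO4 (2.5 equiv), K2CO3 (3 equiv), acetone, reflux
Reagents that add atoms: dimethyl sulfate, COS(=O)(=O)OC
Why: Williamson-type O-alkylation of the strongly acidic hydroxyquinone OH groups proceeds with K2CO3, which is too weak to deprotonate the indole N–H, and both tautomers of 13 give the same dimethyl ether.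

**Compound list**

1 | indoline | C1Cc2ccccc2N1 | starting material
2 | 3-chloro-3-methylbut-1-yne | C#CC(C)(C)Cl | starting material
3 | 1-(2-methylbut-3-yn-2-yl)indoline | C#CC(C)(C)N1CCc2ccccc21 | intermediate
4 | 1-(2-methylbut-3-en-2-yl)indoline | C=CC(C)(C)N1CCc2ccccc21 | intermediate
5 | 7-(3-methylbut-2-en-1-yl)indoline | CC(C)=CCc1cccc2c1NCC2 | intermediate
6 | 7-(3-methylbut-2-en-1-yl)-1H-indole | CC(C)=CCc1cccc2cc[nH]c12 | intermediate
7 | 1H-indole | c1ccc2[nH]ccc2c1 | starting material
8 | 2,5-dichloro-1,4-benzoquinone | O=C1C=C(Cl)C(=O)C=C1Cl | starting material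
9 | 2,5-dichloro-3-(1H-indol-3-yl)benzene-1,4-diol | Oc1cc(Cl)c(O)c(-c2c[nH]c3ccccc23)c1Cl | intermediate
10 | 2,5-dichloro-3-(1H-indol-3-yl)-1,4-benzoquinone | O=C1C=C(Cl)C(=O)C(c2c[nH]c3ccccc23)=C1Cl | intermediate
11 | 2,5-dichloro-3-(1H-indol-3-yl)-6-[7-(3-methylbut-2-en-1-yl)-1H-indol-3-yl]benzene-1,4-diol | Oc1c(Cl)c(-c2c[nH]c3ccccc23)c(O)c(Cl)c1-c1c[nH]c2c(CC=C(C)C)cccc12 | intermediate
12 | 2,5-dichloro-3-(1H-indol-3-yl)-6-[7-(3-methylbut-2-en-1-yl)-1H-indol-3-yl]-1,4-benzoquinone | O=C1C(Cl)=C(c2c[nH]c3ccccc23)C(=O)C(Cl)=C1c1c[nH]c2c(CC=C(C)C)cccc12 | intermediate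
13 | 2,5-dihydroxy-3-(1H-indol-3-yl)-6-[7-(3-methylbut-2-en-1-yl)-1H-indol-3-yl]-1,4-benzoquinone | O=C1C(O)=C(c2c[nH]c3ccccc23)C(=O)C(O)=C1c1c[nH]c2c(CC=C(C)C)cccc12 | intermediate
14 | 2,5-dimethoxy-3-(1H-indol-3-yl)-6-[7-(3-methylbut-2-en-1-yl)-1H-indol-3-yl]-1,4-benzoquinone | COC1=C(c2c[nH]c3ccccc23)C(=O)C(OC)=C(c2c[nH]c3c(CC=C(C)C)cccc23)C1=O | target

**Summary**

Total step count: 8. Longest linear sequence: 7 steps (steps 1, 2, 3, 4, 6, 7, 8, from indoline).

The three steps most likely to fail:

Step 6 (key Michael addition). The mono-indolyl quinone 10 is less electrophilic and more hindered than 8, and the prenyl group limits how strong the acid can be. The fallback reverses the order of fragment union. It sets out from 6, which is added in AcOH to the more electrophilic unsubstituted quinone 8. This gives 2,5-dichloro-3-[7-(3-methylbut-2-en-1-yl)-1H-indol-3-yl]benzene-1,4-diol F3, which is oxidised in the same flask with DDQ to 2,5-dichloro-3-[7-(3-methylbut-2-en-1-yl)-1H-indol-3-yl]-1,4-benzoquinone F4. The sluggish second addition is then forced with a large excess of cheap indole 7 in AcOH, followed by DDQ, and the route is rejoined at 12 (through 11).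

Step 3 (aza-Claisen). The tertiary N-allyl group may ionise and be lost as isoprene, or the new prenyl group may be hydroaminated by N1 under acid. The fallback sets out from indoline 1. Boc2O gives tert-butyl indoline-1-carboxylate F1. Carbamate-directed lithiation at C7 (s-BuLi, TMEDA, Et2O, −78 °C), transmetalation with CuBr·SMe2 and alkylation with prenyl bromide gives tert-butyl 7-(3-methylbut-2-en-1-yl)indoline-1-carboxylate F2. Non-protic Boc removal (TMSOTf, 2,6-lutidine, CH2Cl2, 0 °C; then MeOH) returns to the route at 5.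

Step 8 (O-methylation). Competing N-methylation or incomplete dialkylation of the base-sensitive quinone is possible. The fallback sets out from 12 and bypasses 13. Anhydrous NaOMe in MeOH/THF at 0 °C to rt replaces both vinylic chlorides directly by methoxide through addition–elimination and arrives at 14. It makes no compound outside the list (entry F0).

**Further compounds**

F1 | step 3 | tert-butyl indoline-1-carboxylate | CC(C)(C)OC(=O)N1CCc2ccccc21
F2 | step 3 | tert-butyl 7-(3-methylbut-2-en-1-yl)indoline-1-carboxylate | CC(C)=CCc1cccc2c1N(C(=O)OC(C)(C)C)CC2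
F3 | step 6 | 2,5-dichloro-3-[7-(3-methylbut-2-en-1-yl)-1H-indol-3-yl]benzene-1,4-diol | Oc1cc(Cl)c(O)c(-c2c[nH]c3c(CC=C(C)C)cccc23)c1Cl
F4 | step 6 | 2,5-dichloro-3-[7-(3-methylbut-2-en-1-yl)-1H-indol-3-yl]-1,4-benzoquinone | O=C1C=C(Cl)C(=O)C(c2c[nH]c3c(CC=C(C)C)cccc23)=C1Cl
F0 | step 8 | none | none
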